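Assumption: the target SMILES is read as the (1R,2R,4aR) isomer (naphthalene numbering; hydroperoxy group cis to the C1 methyl, trans to H-2), and its phenol precursor is taken to react from the half-chair in which the C1 methyl is pseudoaxial.

**Retrosynthetic overview** (ring B = saturated ring carrying the side chains; ring C = phenol/dienone ring)
- Last step: the C4a–O bond is made by dearomative para-hydroperoxidation of the 7-hydroxytetralin with O2, which sets the third stereocentre.
- The vinyl group comes from an aryl bromide by Suzuki–Miyaura coupling.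
- Ring C is annulated onto a ring B cyclohexanone with a four-carbon β,β-dibromoenone (substitution, aldol condensation, aromatisation).
- Ring B with both carbon stereocentres comes from 2-methylcyclohex-2-enone: asymmetric conjugate addition of isopropenyl, then anti-selective Michael addition to methyl acrylate.
- Ring order: ring B first, ring C second, dearomatisation last.

**Route**

Step 1
Reactants: 1 2-methylcyclohex-2-en-1-one; 2 prop-1-en-2-ylmagnesium bromide
Product: 4 (2RS,3S)-2-methyl-3-(prop-1-en-2-yl)cyclohexan-1-one, via bromomagnesium enolate 3 (not isolated)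
Conditions: Cu(OTf)2 (3 mol%), leucinol-derived hydroxyalkyl-imidazolinium hexafluorophosphate (chiral alkoxy-NHC precursor, 4 mol%, enantiomer giving 3S), Et2O, −30 °C; then 1 M HCl, 0 °C
Reagents that add atoms: none
Why: Copper-catalysed asymmetric conjugate addition of a Grignard reagent, in which the chiral NHC–copper species delivers isopropenyl to one enone face and sets C3 as S, while C2 stays an epimer mixture because it is re-enolised in step 2.

Step 2
Reactants: 4 (2RS,3S)-2-methyl-3-(prop-1-en-2-yl)cyclohexan-1-one; 5 methyl prop-2-enoate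
Product: 6 methyl 3-[(1R,6R)-1-methyl-2-oxo-6-(prop-1-en-2-yl)cyclohexyl]propanoate
Conditions: KOtBu (0.2 equiv), 5 (1.1 equiv), t-BuOH/THF 1:1, 0 → 25 °C
Reagents that add atoms: none
Why: Base-catalysed Michael addition through the more substituted (thermodynamic) enolate, with the acrylate approaching anti to the neighbouring isopropenyl group so that the quaternary carbon is set 1R (methyl cis, ester arm trans to isopropenyl), as in Robinson annulations of 2,3-disubstituted cyclohexanones.

Step 3
Reactants: 7 butane-2,3-dione
Product: 8 4,4-dibromo-3-methylbut-3-en-2-one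
Conditions: CBr4 (1.0 equiv), PPh3 (1.0 equiv), Zn dust (1.0 equiv), CH2Cl2, 25 °C, 12 h; then 7 (3 equiv), 0 → 25 °C
Reagents that add atoms: carbon tetrabromide, BrC(Br)(Br)Br
Why: Ramirez dibromo-olefination (Wittig-type) of one activated carbonyl of the α-diketone, with excess dione and the lower reactivity of the product enone preventing a second olefination.

Step 4
Reactants: 6 methyl 3-[(1R,6R)-1-methyl-2-oxo-6-(prop-1-en-2-yl)cyclohexyl]propanoate; 8 4,4-dibromo-3-methylbut-3-en-2-one
Product: 10 methyl 3-[(1R,2R)-5-bromo-7-hydroxy-1,6-dimethyl-2-(prop-1-en-2-yl)-1,2,3,4-tetrahydronaphthalen-1-yl]propanoate, via bromo-enedione 9 (not isolated)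
Conditions: KOtBu (2.5 equiv), t-BuOH/THF 1:1, 0 °C; slow addition of 8 (1.2 equiv) over 2 h, then 25 °C; 1 M HCl
Reagents that add atoms: none
Why: Robinson-type benzannulation with a β-halovinyl ketone, in which the only enolisable ring position (C3 of the cyclohexanone) displaces one bromide by addition–elimination (nucleophilic vinylic substitution), the methyl ketone of the resulting 2-ene-1,5-dione closes onto the ring carbonyl by aldol condensation and the dienone tautomerises to the phenol, leaving the second bromide as coupling handle and both stereocentres untouched.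

Step 5
Reactants: 10 methyl 3-[(1R,2R)-5-bromo-7-hydroxy-1,6-dimethyl-2-(prop-1-en-2-yl)-1,2,3,4-tetrahydronaphthalen-1-yl]propanoate
Product: 11 methyl 3-[(1R,2R)-5-ethenyl-7-hydroxy-1,6-dimethyl-2-(prop-1-en-2-yl)-1,2,3,4-tetrahydronaphthalen-1-yl]propanoate
Conditions: Pd(OAc)2 (3 mol%), SPhos (2-dicyclohexylphosphino-2′,6′-dimethoxybiphenyl, 6 mol%), K2CO3 (3 equiv), toluene/H2O 10:1, 80 °C
Reagents that add atoms: vinylboronic acid pinacol ester, C=CB1OC(C)(C)C(C)(C)O1
Why: Suzuki–Miyaura coupling, where the bulky biaryl phosphine lets zerovalent palladium insert into the doubly ortho-substituted aryl bromide while the phenol, ester and isopropenyl group are inert under carbonate.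

Step 6
Reactants: 11 methyl 3-[(1R,2R)-5-ethenyl-7-hydroxy-1,6-dimethyl-2-(prop-1-en-2-yl)-1,2,3,4-tetrahydronaphthalen-1-yl]propanoate
Product: 12 trigonochinene C
Conditions: N-(9-anthracenylmethyl)cinchonidinium or -cinchoninium bromide (C34H33BrN2O, 10 mol%, using the pseudoenantiomer that gives 4aR), Cs2CO3 (20 mol%), tetraphenylporphyrin (C44H30N4, 1 mol%), O2 (1 atm), toluene, green LEDs, −20 °C; filtration through silica
Reagents that add atoms: dioxygen, O=O
Why: Proposed new method: chiral-cation-directed singlet-oxygen dearomatisation, in which only the toluene-soluble ion pair of the phenolate with the chosen cinchona cation reacts quickly with 1O2, the anthracenyl wall held at the phenoxide oxygen (N+ and OH contacts) covers the ring C face anti to the pseudoaxial C1 methyl, and because 1O2 adds suprafacially across the oxygen-bearing C7 and the para carbon C4a (1,4-endoperoxide-like transition state) the face fixed at the oxygen end is relayed to the remote carbon, so the new C–O bond forms on the methyl face to set C4a as R before the peroxy anion is protonated by the next phenol (base and cation turn over); the closest known reaction types are dye-sensitised photooxygenation of para-alkylphenolates to 4-hydroperoxycyclohexa-2,5-dienones and phase-transfer-catalysed asymmetric photooxygenation of β-dicarbonyl enolates.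

**Compound list**
1 | 2-methylcyclohex-2-en-1-one | CC1=CCCCC1=O | starting material
2 | prop-1-en-2-ylmagnesium bromide | CC(=C)[Mg]Br | starting material
3 | bromo{[(3R)-2-methyl-3-(prop-1-en-2-yl)cyclohex-1-en-1-yl]oxy}magnesium (bromomagnesium enolate, not isolated) | Br[Mg]OC1=C(C)[C@@H](C(=C)C)CCC1 | intermediate
4 | (2RS,3S)-2-methyl-3-(prop-1-en-2-yl)cyclohexan-1-one | O=C1CCC[C@H](C(=C)C)C1C | intermediate
5 | methyl prop-2-enoate (methyl acrylate) | C=CC(=O)OC | starting material
6 | methyl 3-[(1R,6R)-1-methyl-2-oxo-6-(prop-1-en-2-yl)cyclohexyl]propanoate | O=C1CCC[C@H](C(=C)C)[C@@]1(C)CCC(=O)OC | intermediate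
7 | butane-2,3-dione | CC(=O)C(C)=O | starting material
8 | 4,4-dibromo-3-methylbut-3-en-2-one | CC(=O)C(C)=C(Br)Br | intermediate
9 | methyl 3-[(1R,6R)-3-(1-bromo-2-methyl-3-oxobut-1-en-1-yl)-1-methyl-2-oxo-6-(prop-1-en-2-yl)cyclohexyl]propanoate (bromo-enedione, C3 and E/Z mixture, not isolated) | O=C1C(C(Br)=C(C)C(C)=O)CC[C@H](C(=C)C)[C@@]1(C)CCC(=O)OC | intermediate
10 | methyl 3-[(1R,2R)-5-bromo-7-hydroxy-1,6-dimethyl-2-(prop-1-en-2-yl)-1,2,3,4-tetrahydronaphthalen-1-yl]propanoate | Brc1c(C)c(O)cc2c1CC[C@H](C(=C)C)[C@@]2(C)CCC(=O)OC | intermediate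
11 | methyl 3-[(1R,2R)-5-ethenyl-7-hydroxy-1,6-dimethyl-2-(prop-1-en-2-yl)-1,2,3,4-tetrahydronaphthalen-1-yl]propanoate | C=Cc1c(C)c(O)cc2c1CC[C@H](C(=C)C)[C@@]2(C)CCC(=O)OC | intermediate
12 | trigonochinene C, methyl 3-[(1R,2R,4aR)-5-ethenyl-4a-hydroperoxy-1,6-dimethyl-7-oxo-2-(prop-1-en-2-yl)-1,2,3,4,4a,7-hexahydronaphthalen-1-yl]propanoate | C=CC1=C(C)C(=O)C=C2[C@]1(OO)CC[C@H](C(=C)C)[C@@]2(C)CCC(=O)OC | target

**Step count**
Total: 6 steps. Longest linear sequence: 5 steps (1 → 2 → 4 → 5 → 6); step 3 prepares the annulation partner.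

**Three steps most likely to fail**

Step 4 (benzannulation). The enolate may attack the hindered, twisted dibromoenone slowly, and the enone can self-condense or be attacked by alkoxide. The fallback sets out from 6 and comes back at 11, so 8, 10 and step 5 are not needed. Compound 6 is silylated (TMSOTf, Et3N, CH2Cl2, 0 °C) to the silyl enol ether methyl 3-[(1R,6R)-1-methyl-6-(prop-1-en-2-yl)-2-(trimethylsilyloxy)cyclohex-2-en-1-yl]propanoate F1. Heating with 2,2,5,6-tetramethyl-4H-1,3-dioxin-4-one in toluene at 110 °C (acylketene hetero-Diels–Alder, then loss of silanol) gives the γ-pyrone methyl 3-[(7R,8R)-2,3,8-trimethyl-4-oxo-7-(prop-1-en-2-yl)-5,6,7,8-tetrahydro-4H-chromen-8-yl]propanoate F2. Vinylmagnesium bromide with LaCl3·2LiCl at −78 °C adds to the pyrone carbonyl, which should react before the methyl ester, though that selectivity is the weak point of this fallback. HBF4·OEt2 then ionises the carbinol to (7R,8R)-4-ethenyl-8-(3-methoxy-3-oxopropyl)-2,3,8-trimethyl-7-(prop-1-en-2-yl)-5,6,7,8-tetrahydrochromenylium tetrafluoroborate F3. Aqueous NaHCO3 in MeCN opens the pyrylium ring and its 2-methyl group closes onto the ring ketone (the classical pyrylium-to-phenol conversion), giving 11 with the vinyl group already in place.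

Step 6 (new hydroperoxidation). The ion pair may not override the substrate's own facial bias, or background oxidation of the alkenes may compete. The fallback uses known chemistry, sets out from 11 and comes back at 12. It is the dye-sensitised photooxygenation of the phenolate without a chiral cation (rose bengal disodium salt, O2, green light, K2CO3, MeOH/CH2Cl2, −20 °C), the established route from para-alkylphenols to 4-hydroperoxy-dienones. Selectivity is then substrate-controlled, so 12 is separated by chromatography from its epimer methyl 3-[(1R,2R,4aS)-5-ethenyl-4a-hydroperoxy-1,6-dimethyl-7-oxo-2-(prop-1-en-2-yl)-1,2,3,4,4a,7-hexahydronaphthalen-1-yl]propanoate F4. The epimer is returned to 11 with Zn/AcOH (reductive re-aromatisation) and recycled.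

Step 2 (quaternary centre). Alkylation at the less substituted α-carbon or double addition may erode the yield. The fallback sets out from 4 and comes back at 6. Condensation of 4 with (R)-1-phenylethan-1-amine (toluene, Dean–Stark) gives the imine (1R)-N-[(3S)-2-methyl-3-(prop-1-en-2-yl)cyclohexylidene]-1-phenylethan-1-amine F5. Its more substituted secondary enamine tautomer adds to methyl acrylate only at the methyl-bearing carbon (aza-ene-type Michael addition of a chiral imine). The (R)-amine is chosen as the enantiomer whose facial preference should match the anti approach; this is to be confirmed on the first run. 10% aqueous AcOH then hydrolyses the adduct to 6.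

Further compounds
F1 | step 4 | methyl 3-[(1R,6R)-1-methyl-6-(prop-1-en-2-yl)-2-(trimethylsilyloxy)cyclohex-2-en-1-yl]propanoate | C[Si](C)(C)OC1=CCC[C@H](C(=C)C)[C@@]1(C)CCC(=O)OC
F2 | step 4 | methyl 3-[(7R,8R)-2,3,8-trimethyl-4-oxo-7-(prop-1-en-2-yl)-5,6,7,8-tetrahydro-4H-chromen-8-yl]propanoate | O=C1C(C)=C(C)OC2=C1CC[C@H](C(=C)C)[C@@]2(C)CCC(=O)OC
F3 | step 4 | (7R,8R)-4-ethenyl-8-(3-methoxy-3-oxopropyl)-2,3,8-trimethyl-7-(prop-1-en-2-yl)-5,6,7,8-tetrahydrochromenylium tetrafluoroborate | C=CC1=C(C)C(C)=[O+]C2=C1CC[C@H](C(=C)C)[C@@]2(C)CCC(=O)OC.F[B-](F)(F)F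
F4 | step 6 | methyl 3-[(1R,2R,4aS)-5-ethenyl-4a-hydroperoxy-1,6-dimethyl-7-oxo-2-(prop-1-en-2-yl)-1,2,3,4,4a,7-hexahydronaphthalen-1-yl]propanoate | C=CC1=C(C)C(=O)C=C2[C@@]1(OO)CC[C@H](C(=C)C)[C@@]2(C)CCC(=O)OC
F5 | step 2 | (1R)-N-[(3S)-2-methyl-3-(prop-1-en-2-yl)cyclohexylidene]-1-phenylethan-1-amine | C[C@@H](N=C1CCC[C@H](C(=C)C)C1C)c1ccccc1
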